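**Strategy**

Everything rests on cutting the C7–C8 bond of the glycerol chain: C7 is the benzylic carbinol carbon on the catechol ring, C8 the carbon bearing the guaiacyl ether oxygen and the C9 hydroxymethyl. With C9 at the carboxyl level, C8 is the α-carbon of an aryloxyacetyl imide and C7 an aldehyde carbon, so one auxiliary-controlled anti-glycolate aldol addition joins the two halves and sets the erythro (7S,8R) hydroxy/aryloxy pair at once. The precursor is the (R)-4-benzyloxazolidinone imide of the guaiacyloxyacetic acid, its propyl chain carried as a methyl ester; one later LiBH4 reduction converts imide carbonyl and ester into both primary alcohols.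

Key step: step 2

Remark: the target is (7S,8R), i.e. erythro, which is the 2,3-anti arrangement in the zigzag drawing of the aldol adduct. The three starting materials are taken to be catalogue compounds.

**Route**

Step 1
Reactants: 1 methyl 3-(4-hydroxy-3-methoxyphenyl)propanoate; 2 (R)-4-benzyl-3-(chloroacetyl)oxazolidin-2-one
Product: 3 (R)-4-benzyl-3-{2-[2-methoxy-4-(3-methoxy-3-oxopropyl)phenoxy]acetyl}oxazolidin-2-one
Conditions: K2CO3 (1.5 equiv), NaI (cat.), acetone, 50 °C
Reagents that add atoms: none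
Why: Williamson ether synthesis, in which the guaiacol-type phenoxide displaces halide (after in-situ Finkelstein exchange) by SN2 at the doubly activated α-carbon of the chloroacetyl imide; the phenoxide is a weaker base than the oxazolidinone anion, so acyl transfer from the imide should not compete, and no stereocentre is formed.

Step 2
Reactants: 3 (R)-4-benzyl-3-{2-[2-methoxy-4-(3-methoxy-3-oxopropyl)phenoxy]acetyl}oxazolidin-2-one; 4 3,4-bis(benzyloxy)benzaldehyde
Product: 6 (R)-4-benzyl-3-[(2S,3S)-3-[3,4-bis(benzyloxy)phenyl]-3-hydroxy-2-[2-methoxy-4-(3-methoxy-3-oxopropyl)phenoxy]propanoyl]oxazolidin-2-one, via O-trimethylsilyl ether 5 (not isolated)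
Conditions: MgCl2 (0.2 equiv), Et3N (2 equiv), TMSCl (1.5 equiv), EtOAc, 23 °C; then TFA (cat.), MeOH, rt
Reagents that add atoms: none
Why: Magnesium halide-catalysed direct anti-aldol addition of an N-acyloxazolidinone by soft enolisation: MgCl2 binds both imide carbonyls of 3, Et3N removes the acidified C8–H to give the chelated Z-enolate (aryloxy cis to O–Mg, enforced by A(1,3) strain), this adds to the Mg-bound aldehyde 4, and TMSCl silylates the aldolate to 5, which frees Mg for turnover and blocks retro-aldol. The closest known reaction type is this same anti-aldol of chiral N-acyloxazolidinones with non-enolisable aromatic aldehydes, here applied to an aryloxyacetyl (glycolate) acyl group. No ring is closed. C8 is controlled by the auxiliary: in the chelate the C4 benzyl group covers one enolate face, so the aldehyde arrives on the other (the sense seen in alkylation of chelated imide enolates), which for the (R)-auxiliary should give the 2S centre of the imide, i.e. 8R of the target. C7 is controlled by the closed boat-like transition state of the chelated Z-enolate, which should place hydroxyl and aryloxy anti (erythro), i.e. 3S of the imide and 7S of the target. The step needs anti over syn and one enolate face, secured by the fixed Z geometry, the two-point Mg chelate and the non-enolisable aldehyde; the methyl ester CH2 is far less acidic than the imide CH2 and should not be enolised, and the benzyl ethers are inert.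

Step 3
Reactants: 6 (R)-4-benzyl-3-[(2S,3S)-3-[3,4-bis(benzyloxy)phenyl]-3-hydroxy-2-[2-methoxy-4-(3-methoxy-3-oxopropyl)phenoxy]propanoyl]oxazolidin-2-one
Product: 7 (1S,2R)-1-[3,4-bis(benzyloxy)phenyl]-2-[4-(3-hydroxypropyl)-2-methoxyphenoxy]propane-1,3-diol
Conditions: LiBH4 (5 equiv), MeOH (5 equiv), THF, 0 °C to rt; aq. NH4Cl
Reagents that add atoms: none
Why: Reductive cleavage of the N-acyloxazolidinone with LiBH4 (hydride attack at the exocyclic imide carbonyl) together with LiBH4 reduction of the methyl ester should deliver both primary alcohols in one operation, while C7, C8, the benzyl ethers and the aryl ether are not touched by borohydride.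

Step 4
Reactants: 7 (1S,2R)-1-[3,4-bis(benzyloxy)phenyl]-2-[4-(3-hydroxypropyl)-2-methoxyphenoxy]propane-1,3-diol
Product: 8 (1S,2R)-1-(3,4-dihydroxyphenyl)-2-[4-(3-hydroxypropyl)-2-methoxyphenoxy]propane-1,3-diol
Conditions: H2 (1 atm), 10% Pd/C, EtOAc/EtOH, rt, stopped when 7 is consumed
Reagents that add atoms: none
Why: Catalytic hydrogenolysis of the two aryl benzyl ethers, which under neutral conditions should cleave much faster than the secondary benzylic C7–OH or the C8–O aryl ether, frees the catechol without touching either stereocentre.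

**Compound list**

1 | methyl 3-(4-hydroxy-3-methoxyphenyl)propanoate | COC(=O)CCc1ccc(O)c(OC)c1 | starting material
2 | (R)-4-benzyl-3-(chloroacetyl)oxazolidin-2-one | O=C(CCl)N1[C@H](Cc2ccccc2)COC1=O | starting material
3 | (R)-4-benzyl-3-{2-[2-methoxy-4-(3-methoxy-3-oxopropyl)phenoxy]acetyl}oxazolidin-2-one | COC(=O)CCc1ccc(OCC(=O)N2[C@H](Cc3ccccc3)COC2=O)c(OC)c1 | intermediate
4 | 3,4-bis(benzyloxy)benzaldehyde | O=Cc1ccc(OCc2ccccc2)c(OCc2ccccc2)c1 | starting material
5 | (R)-4-benzyl-3-[(2S,3S)-3-[3,4-bis(benzyloxy)phenyl]-2-[2-methoxy-4-(3-methoxy-3-oxopropyl)phenoxy]-3-(trimethylsilyloxy)propanoyl]oxazolidin-2-one | COC(=O)CCc1ccc(O[C@H](C(=O)N2[C@H](Cc3ccccc3)COC2=O)[C@@H](O[Si](C)(C)C)c2ccc(OCc3ccccc3)c(OCc3ccccc3)c2)c(OC)c1 | intermediate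
6 | (R)-4-benzyl-3-[(2S,3S)-3-[3,4-bis(benzyloxy)phenyl]-3-hydroxy-2-[2-methoxy-4-(3-methoxy-3-oxopropyl)phenoxy]propanoyl]oxazolidin-2-one | COC(=O)CCc1ccc(O[C@H](C(=O)N2[C@H](Cc3ccccc3)COC2=O)[C@@H](O)c2ccc(OCc3ccccc3)c(OCc3ccccc3)c2)c(OC)c1 | intermediate
7 | (1S,2R)-1-[3,4-bis(benzyloxy)phenyl]-2-[4-(3-hydroxypropyl)-2-methoxyphenoxy]propane-1,3-diol | COc1cc(CCCO)ccc1O[C@H](CO)[C@@H](O)c1ccc(OCc2ccccc2)c(OCc2ccccc2)c1 | intermediate
8 | (1S,2R)-1-(3,4-dihydroxyphenyl)-2-[4-(3-hydroxypropyl)-2-methoxyphenoxy]propane-1,3-diol | COc1cc(CCCO)ccc1O[C@H](CO)[C@@H](O)c1ccc(O)c(O)c1 | target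

**Totals**

Total step count: 4. Longest linear sequence: 4 steps (1 → 3 → 6 → 7 → 8).

**Steps most likely to fail**

Step 2 (key step). The aryloxy and ortho-methoxy oxygens may compete for magnesium and change the enolate chelate, which would erode facial and anti/syn selectivity. Addition to the electron-rich aldehyde may also be slow or reverse before silylation. The fallback sets out from 1 and returns at 7; it forms the same bond by a boron syn-glycolate aldol and corrects C7 afterwards.
- Phenol 1 is alkylated as in step 1, but with (S)-4-benzyl-3-(chloroacetyl)oxazolidin-2-one, to give (S)-4-benzyl-3-{2-[2-methoxy-4-(3-methoxy-3-oxopropyl)phenoxy]acetyl}oxazolidin-2-one F1.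
- Its dibutylboron Z-enolate (Bu2BOTf, iPr2NEt, CH2Cl2, −78 to 0 °C, then 4, oxidative work-up) should give the Evans syn-aldol adduct (S)-4-benzyl-3-[(2S,3R)-3-[3,4-bis(benzyloxy)phenyl]-3-hydroxy-2-[2-methoxy-4-(3-methoxy-3-oxopropyl)phenoxy]propanoyl]oxazolidin-2-one F2. In F2, C8 already has the configuration of the target and C7 is epimeric.
- LiBH4 as in step 3 should give the threo triol (1R,2R)-1-[3,4-bis(benzyloxy)phenyl]-2-[4-(3-hydroxypropyl)-2-methoxyphenoxy]propane-1,3-diol F3.
- Exhaustive Mitsunobu esterification (4-nitrobenzoic acid, PPh3, DIAD, THF, 0 °C to rt) esterifies the two primary alcohols and inverts the benzylic carbinol by SN2. This should give (1S,2R)-1-[3,4-bis(benzyloxy)phenyl]-2-{2-methoxy-4-[3-(4-nitrobenzoyloxy)propyl]phenoxy}propane-1,3-diyl bis(4-nitrobenzoate) F4.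
- Methanolysis (K2CO3, MeOH, rt) then frees 7.

Step 1. Phenoxide or carbonate may attack the imide carbonyl and cleave the auxiliary, or base-induced self-condensation of the chloroacetyl imide may outrun O-alkylation. The fallback sets out from 1 and returns at 3; it builds the ether on a simple ester and attaches the auxiliary last.
- Alkylation of 1 with tert-butyl bromoacetate (K2CO3, acetone) gives methyl 3-[4-(2-tert-butoxy-2-oxoethoxy)-3-methoxyphenyl]propanoate F5.
- TFA in CH2Cl2 removes the tert-butyl group selectively to give 2-[2-methoxy-4-(3-methoxy-3-oxopropyl)phenoxy]acetic acid F6.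
- The pivaloyl mixed anhydride of F6 (PivCl, Et3N, THF, −20 °C) acylates (R)-4-benzyl-2-oxazolidinone (LiCl, rt) to give 3.

Step 3. Under basic borohydride conditions the anti-aldol adduct may undergo retro-aldol cleavage or epimerisation at the α-aryloxy centre, the oxazolidinone ring may open by endocyclic attack, or ester reduction may stall. The fallback sets out from 6 and returns at 7; it separates cleavage from reduction and reduces under non-basic conditions.
- LiOH/H2O2 (THF/H2O, 0 °C to rt) removes the auxiliary and saponifies the methyl ester to give (2S,3S)-3-[3,4-bis(benzyloxy)phenyl]-2-[4-(2-carboxyethyl)-2-methoxyphenoxy]-3-hydroxypropanoic acid F7.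
- BH3·THF (0 °C to rt) reduces both carboxylic acids to the primary alcohols of 7.

**Further compounds**

F1 | step 2 | (S)-4-benzyl-3-{2-[2-methoxy-4-(3-methoxy-3-oxopropyl)phenoxy]acetyl}oxazolidin-2-one | COC(=O)CCc1ccc(OCC(=O)N2[C@@H](Cc3ccccc3)COC2=O)c(OC)c1
F2 | step 2 | (S)-4-benzyl-3-[(2S,3R)-3-[3,4-bis(benzyloxy)phenyl]-3-hydroxy-2-[2-methoxy-4-(3-methoxy-3-oxopropyl)phenoxy]propanoyl]oxazolidin-2-one | COC(=O)CCc1ccc(O[C@H](C(=O)N2[C@@H](Cc3ccccc3)COC2=O)[C@H](O)c2ccc(OCc3ccccc3)c(OCc3ccccc3)c2)c(OC)c1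
F3 | step 2 | (1R,2R)-1-[3,4-bis(benzyloxy)phenyl]-2-[4-(3-hydroxypropyl)-2-methoxyphenoxy]propane-1,3-diol | COc1cc(CCCO)ccc1O[C@H](CO)[C@H](O)c1ccc(OCc2ccccc2)c(OCc2ccccc2)c1
F4 | step 2 | (1S,2R)-1-[3,4-bis(benzyloxy)phenyl]-2-{2-methoxy-4-[3-(4-nitrobenzoyloxy)propyl]phenoxy}propane-1,3-diyl bis(4-nitrobenzoate) | COc1cc(CCCOC(=O)c2ccc(cc2)[N+](=O)[O-])ccc1O[C@H](COC(=O)c1ccc(cc1)[N+](=O)[O-])[C@@H](OC(=O)c1ccc(cc1)[N+](=O)[O-])c1ccc(OCc2ccccc2)c(OCc2ccccc2)c1
F5 | step 1 | methyl 3-[4-(2-tert-butoxy-2-oxoethoxy)-3-methoxyphenyl]propanoate | COC(=O)CCc1ccc(OCC(=O)OC(C)(C)C)c(OC)c1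
F6 | step 1 | 2-[2-methoxy-4-(3-methoxy-3-oxopropyl)phenoxy]acetic acid | COC(=O)CCc1ccc(OCC(O)=O)c(OC)c1
F7 | step 3 | (2S,3S)-3-[3,4-bis(benzyloxy)phenyl]-2-[4-(2-carboxyethyl)-2-methoxyphenoxy]-3-hydroxypropanoic acid | COc1cc(CCC(O)=O)ccc1O[C@H](C(O)=O)[C@@H](O)c1ccc(OCc2ccccc2)c(OCc2ccccc2)c1
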